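The pyranone ring C is cut at C4a–C4, C4–C3 and O1–C2. The feature used is that C4, C3 and C2 form a three-carbon bridge between ring A and ring B, with O1 on C8a next to the prenylated C8. Carbon monoxide supplies C4. A ring-B arylacetylene that already carries the (R)-epoxide supplies C3 and C2. One palladium-catalysed operation joins both to a ring-A ortho-iodophenol and closes ring C as a flavone. That iodophenol has a single free hydroxyl, wedged between iodine and prenyl, so only the 8-prenyl isomer can arise. C2 becomes stereogenic afterwards by ligand-controlled hydride addition, and buffered fluoride then frees the phenols.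

Key step: step 9

Assumption: (S)-DTBM-SEGPHOS is taken to direct hydride to the Re face of C2, by analogy with the sense BINAP-type ligands show on β-aryl cyclic acceptors. This is to be checked on a simple model flavone, and the antipodal ligand is used if the sense is opposite.

Step 1
Reactants: 1 phloroglucinol; 2 prenyl bromide
Product: 3 2-prenylphloroglucinol
Conditions: 1 (3 equiv), KOH (1 equiv), 2 (1 equiv), H2O, 0 °C to rt; work-up at pH 6
Reagents that add atoms: none
Why: C-alkylation of the ambident phloroglucinolate, which reacts at carbon in water because its oxygens are solvated, while the excess of cheap, water-soluble 1 suppresses a second alkylation.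

Step 2
Reactants: 3 2-prenylphloroglucinol
Product: 4 2-iodo-4-prenylbenzene-1,3,5-triol
Conditions: I2 (1.0 equiv), NaHCO3, THF/H2O, 0 °C, dark, short contact; used at once
Reagents that add atoms: iodine, II
Why: Electrophilic aromatic iodination of a phloroglucinol under bicarbonate should far outrun attack of iodine on the trisubstituted alkene, and only one mono-iodide is possible because the two ring C–H positions of 3 are equivalent by symmetry.

Step 3
Reactants: 4 2-iodo-4-prenylbenzene-1,3,5-triol
Product: 5 3,5-bis(tert-butyldimethylsilyloxy)-2-iodo-6-prenylphenol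
Conditions: TBSCl (2.05 equiv), imidazole, DMF, −10 to 0 °C
Reagents that add atoms: tert-butyldimethylsilyl chloride, CC(C)(C)[Si](C)(C)Cl
Why: Sterically governed O-silylation, in which the hydroxyl between iodine and prenyl has two ortho substituents and reacts last with the bulky chlorosilane, so the two hydroxyls with an ortho hydrogen are capped and the future O1 stays free.

Step 4
Reactants: 6 4-iodophenol; 2 prenyl bromide
Product: 7 4-iodo-2-prenylphenol
Conditions: NaH (1.0 equiv), toluene, 0 °C to rt, then 2
Reagents that add atoms: none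
Why: Ortho-C-alkylation of a sodium phenoxide in a non-polar solvent, where the tight ion pair delivers the allylic bromide to the ortho carbon, and the para position is blocked by iodine.

Step 5
Reactants: 7 4-iodo-2-prenylphenol
Product: 8 (4-iodo-2-prenylphenoxy)triisopropylsilane
Conditions: TIPSCl, imidazole, DMF, rt
Reagents that add atoms: triisopropylsilyl chloride, CC(C)[Si](Cl)(C(C)C)C(C)C
Why: Imidazole-promoted O-silylation, with TIPS chosen because this ether must outlast carbonate in methanol, Oxone at pH 10.5 and warm diethylamine, since its early loss would let the phenoxide open the neighbouring epoxide.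

Step 6
Reactants: 8 (4-iodo-2-prenylphenoxy)triisopropylsilane; 9 trimethylsilylacetylene
Product: 10 triisopropyl{2-prenyl-4-[(trimethylsilyl)ethynyl]phenoxy}silane
Conditions: PdCl2(PPh3)2 (2 mol %), CuI (4 mol %), Et3N, THF, rt
Reagents that add atoms: none
Why: Sonogashira coupling, which proceeds at room temperature with an aryl iodide and so leaves the prenyl alkene and the silyl ether unstressed.

Step 7
Reactants: 10 triisopropyl{2-prenyl-4-[(trimethylsilyl)ethynyl]phenoxy}silane
Product: 11 (4-ethynyl-2-prenylphenoxy)triisopropylsilane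
Conditions: K2CO3 (0.2 equiv), MeOH/CH2Cl2, rt
Reagents that add atoms: none
Why: Base-catalysed methanolysis of the C(sp)–SiMe3 bond, to which the hindered aryl TIPS ether is inert, and it is run before any epoxide is present.

Step 8
Reactants: 11 (4-ethynyl-2-prenylphenoxy)triisopropylsilane
Product: 12 (R)-{2-[(3,3-dimethyloxiran-2-yl)methyl]-4-ethynylphenoxy}triisopropylsilane
Conditions: D-fructose-derived Shi ketone (1,2:4,5-di-O-isopropylidene-β-D-erythro-2,3-hexodiulo-2,6-pyranose, 30 mol %), Oxone (2KHSO5·KHSO4·K2SO4), K2CO3, Bu4NHSO4 (cat.), MeCN/dimethoxymethane, aq. Na2B4O7/Na2EDTA buffer (pH 10.5), 0 °C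
Reagents that add atoms: potassium peroxymonosulfate (active part of Oxone), [K+].[O-]S(=O)(=O)OO
Why: Shi asymmetric epoxidation, in which the dioxirane of the D-fructose-derived ketone transfers oxygen through the spiro transition state to the alkene face that makes the CH–O carbon (R), as for other 2-methylalk-2-enes, while the terminal alkyne is much less reactive toward dioxiranes.

Step 9
Reactants: 5 3,5-bis(tert-butyldimethylsilyloxy)-2-iodo-6-prenylphenol; 12 (R)-{2-[(3,3-dimethyloxiran-2-yl)methyl]-4-ethynylphenoxy}triisopropylsilane; 13 carbon monoxide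
Product: 16 5,7-bis(tert-butyldimethylsilyloxy)-2-{3-[((2R)-3,3-dimethyloxiran-2-yl)methyl]-4-(triisopropylsilyloxy)phenyl}-8-prenyl-4H-chromen-4-one, via ortho-hydroxyaryl ynone 14 (not isolated), via diethylamino enaminone 15 (not isolated)
Conditions: PdCl2(dppf) (5 mol %), CO (10 bar), anhydrous Et2NH/THF 1:1, 60 °C, no copper salt
Reagents that add atoms: none
Why: Zerovalent palladium, formed from PdCl2(dppf) under CO and amine, inserts into the C4a–I bond of 5, CO migrates in to give the aroylpalladium iodide, and the acetylide made from 12 and Et2NH is transferred and reductively eliminated, which forms C4a–C4 and C4–C3 in ynone 14. Et2NH then adds to the alkyne carbon that bears ring B to give enaminone 15, and the neighbouring phenol oxygen attacks this carbon (6-endo-trig) and expels the amine, which forms O1–C2 and closes ring C; this amine detour keeps the ynone from the 5-exo-dig closure to an aurone. The closest known reaction type is this very one, the carbonylative Sonogashira coupling and annulation of ortho-iodophenols with terminal arylacetylenes to flavones in a secondary amine. No stereocentre is created, and the (R)-epoxide carbon lies outside the reacting π system with no acid or free phenoxide near it, so it should pass through unchanged. The regiochemical demand, 8-prenyl and not 6-prenyl, is met by the substrate alone, since the oxygen between the iodinated and the prenylated carbon is the only one without a silyl group. The chemoselectivity demand, CO uptake before alkyne transfer, is served by leaving out copper and by CO pressure, and the two ortho substituents of the aroylpalladium slow its capture by the amine.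

Step 10
Reactants: 16 tris-silyl flavone
Product: 18 (2S)-5,7-bis(tert-butyldimethylsilyloxy)-2-{3-[((2R)-3,3-dimethyloxiran-2-yl)methyl]-4-(triisopropylsilyloxy)phenyl}-8-prenylchroman-4-one, via silyl enol ether 17 (not isolated)
Conditions: Cu(OAc)2 (5 mol %), (S)-DTBM-SEGPHOS (5.5 mol %), (EtO)2MeSiH (3 equiv), toluene, 0 °C to rt; then pH 7 phosphate buffer, THF
Reagents that add atoms: none
Why: Asymmetric CuH-catalysed 1,4-hydrosilylation, established for β,β-disubstituted cyclic enones and for 4H-chromen-4-ones, in which the bulky bisphosphine on copper admits hydride only to the Re face of C2 (giving 2S), the enolate is held as silyl enol ether 17 so that neither ring opening nor carbonyl reduction follows, and the unactivated prenyl alkene, the epoxide and the aryl silyl ethers are inert to CuH.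

Step 11
Reactants: 18 tris-silyl (2S)-flavanone
Product: 19 (2S)-5,7-dihydroxy-2-{3-[((2R)-3,3-dimethyloxiran-2-yl)methyl]-4-hydroxyphenyl}-8-prenylchroman-4-one (target)
Conditions: Bu4NF (3.3 equiv), AcOH (3.6 equiv), THF, 0 °C; pH 7 buffer work-up, chromatography on neutral reversed-phase silica
Reagents that add atoms: none
Why: Fluoride-induced cleavage of aryl silyl ethers, with acetic acid protonating each phenoxide as it is released, so that the ring-B oxygen cannot open the adjacent epoxide and ring C cannot open to the chalcone, which preserves both stereocentres.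

Compound list
1 | phloroglucinol | Oc1cc(O)cc(O)c1 | starting material
2 | prenyl bromide | CC(C)=CCBr | starting material
3 | 2-prenylphloroglucinol | CC(C)=CCc1c(O)cc(O)cc1O | intermediate
4 | 2-iodo-4-prenylbenzene-1,3,5-triol | CC(C)=CCc1c(O)cc(O)c(I)c1O | intermediate
5 | 3,5-bis(tert-butyldimethylsilyloxy)-2-iodo-6-prenylphenol | CC(C)=CCc1c(O[Si](C)(C)C(C)(C)C)cc(O[Si](C)(C)C(C)(C)C)c(I)c1O | intermediate
6 | 4-iodophenol | Oc1ccc(I)cc1 | starting material
7 | 4-iodo-2-prenylphenol | CC(C)=CCc1cc(I)ccc1O | intermediate
8 | (4-iodo-2-prenylphenoxy)triisopropylsilane | CC(C)=CCc1cc(I)ccc1O[Si](C(C)C)(C(C)C)C(C)C | intermediate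
9 | trimethylsilylacetylene | C#C[Si](C)(C)C | starting material
10 | triisopropyl{2-prenyl-4-[(trimethylsilyl)ethynyl]phenoxy}silane | CC(C)=CCc1cc(C#C[Si](C)(C)C)ccc1O[Si](C(C)C)(C(C)C)C(C)C | intermediate
11 | (4-ethynyl-2-prenylphenoxy)triisopropylsilane | CC(C)=CCc1cc(C#C)ccc1O[Si](C(C)C)(C(C)C)C(C)C | intermediate
12 | (R)-{2-[(3,3-dimethyloxiran-2-yl)methyl]-4-ethynylphenoxy}triisopropylsilane | C#Cc1ccc(O[Si](C(C)C)(C(C)C)C(C)C)c(C[C@H]2OC2(C)C)c1 | intermediate
13 | carbon monoxide | [C-]#[O+] | starting material
14 | 1-[4,6-bis(tert-butyldimethylsilyloxy)-2-hydroxy-3-prenylphenyl]-3-{3-[((2R)-3,3-dimethyloxiran-2-yl)methyl]-4-(triisopropylsilyloxy)phenyl}prop-2-yn-1-one | CC(C)=CCc1c(O[Si](C)(C)C(C)(C)C)cc(O[Si](C)(C)C(C)(C)C)c(C(=O)C#Cc2ccc(O[Si](C(C)C)(C(C)C)C(C)C)c(C[C@H]3OC3(C)C)c2)c1O | intermediate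
15 | 3-(diethylamino)prop-2-en-1-one adduct of 14 (alkene geometry not defined) | CC(C)=CCc1c(O[Si](C)(C)C(C)(C)C)cc(O[Si](C)(C)C(C)(C)C)c(C(=O)C=C(N(CC)CC)c2ccc(O[Si](C(C)C)(C(C)C)C(C)C)c(C[C@H]3OC3(C)C)c2)c1O | intermediate
16 | tris-silyl flavone (2,3-didehydro form of 18) | CC(C)=CCc1c(O[Si](C)(C)C(C)(C)C)cc(O[Si](C)(C)C(C)(C)C)c2c1OC(c1ccc(O[Si](C(C)C)(C(C)C)C(C)C)c(C[C@H]3OC3(C)C)c1)=CC2=O | intermediate
17 | (2S)-4-[diethoxy(methyl)silyloxy]-2H-chromene (silyl enol ether of 18) | CC(C)=CCc1c(O[Si](C)(C)C(C)(C)C)cc(O[Si](C)(C)C(C)(C)C)c2c1O[C@H](c1ccc(O[Si](C(C)C)(C(C)C)C(C)C)c(C[C@H]3OC3(C)C)c1)C=C2O[Si](C)(OCC)OCC | intermediate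
18 | tris-silyl (2S)-flavanone | CC(C)=CCc1c(O[Si](C)(C)C(C)(C)C)cc(O[Si](C)(C)C(C)(C)C)c2c1O[C@H](c1ccc(O[Si](C(C)C)(C(C)C)C(C)C)c(C[C@H]3OC3(C)C)c1)CC2=O | intermediate
19 | (2S)-5,7-dihydroxy-2-{3-[((2R)-3,3-dimethyloxiran-2-yl)methyl]-4-hydroxyphenyl}-8-prenylchroman-4-one | CC(C)=CCc1c(O)cc(O)c2c1O[C@H](c1ccc(O)c(C[C@H]3OC3(C)C)c1)CC2=O | target

Total step count: 11.
Longest linear sequence: 8 steps (steps 4 to 11, from 4-iodophenol).

Steps most likely to fail

**Step 9.**
- What may go wrong: oxidative addition may be sluggish at the crowded, electron-rich C–I bond.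
- The alkyne may couple before CO is taken up, followed by five-membered ring closure.
- Diethylamine may capture the aroylpalladium.
- Warm amine may erode the ring-A silyl ethers.
- Fallback: the same three bonds are built with stoichiometric organometallic chemistry, without palladium or CO gas, setting out from 5 and 12.
- Alkyne 12 is lithiated (n-BuLi, THF, −78 °C) and acylated with N-methoxy-N-methylcarbamoyl chloride to give the Weinreb propiolamide F1.
- Iodophenol 5 is deprotonated with MeMgCl in the presence of LiCl and then undergoes iodine–magnesium exchange with i-PrMgCl at −20 °C, giving the magnesiated phenoxide F2.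
- F2 is acylated by F1 and, after an NH4Cl quench, gives ynone 14, now isolated. Here the fallback rejoins the route.
- Et2NH in THF at rt to 40 °C then takes 14 through 15 to 16.

**Step 10.**
- What may go wrong: hydride transfer to the electron-rich vinylogous ester may be slow.
- Facial selectivity may be insufficient.
- The ring-A phenoxide may be lost from the copper enolate by β-elimination, opening the ring.
- Competing 1,2-reduction may occur.
- Fallback: resolution replaces induction, setting out from 16.
- A non-selective 1,4-hydrosilylation uses the more reactive achiral system Cu(OAc)2, 1,2-bis(diphenylphosphino)benzene and (EtO)2MeSiH. It gives the C2-epimeric silyl enol ether F3 and, after buffer hydrolysis, the C2-epimeric flavanone mixture F4.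
- Noyori–Ikariya transfer hydrogenation is run as a kinetic resolution: Cp*RhCl[(R,R)-TsDPEN], HCO2Na, H2O/EtOAc, rt, a neutral medium chosen for the epoxide. It should reduce the 2R epimer faster, giving the cis-(2R,4R)-flavan-4-ol F5.
- F5 is removed by chromatography. The unreacted 2S epimer is 18, where the route is rejoined.

**Step 11.**
- What may go wrong: the freed ring-B oxygen may attack the adjacent epoxide.
- Base may open ring C, with loss of configuration at C2.
- Acid may open the epoxide during purification.
- Fallback: the phenols are unmasked by neutral acyl transfer instead of by fluoride, setting out from 18.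
- The silyl ethers are exchanged for acetates in one operation (CsF, excess Ac2O, MeCN, 0 °C). Each phenoxide is trapped by the anhydride as it forms, giving the triacetate F6.
- The aryl acetates are then removed under neutral conditions (NH4OAc, aqueous MeOH, rt), which leads directly to 19.

Further compounds
F1 | step 9 | 3-{3-[((2R)-3,3-dimethyloxiran-2-yl)methyl]-4-(triisopropylsilyloxy)phenyl}-N-methoxy-N-methylprop-2-ynamide | CON(C)C(=O)C#Cc1ccc(O[Si](C(C)C)(C(C)C)C(C)C)c(C[C@H]2OC2(C)C)c1
F2 | step 9 | chloromagnesium 3,5-bis(tert-butyldimethylsilyloxy)-2-(chloromagnesio)-6-prenylphenoxide | CC(C)=CCc1c(O[Si](C)(C)C(C)(C)C)cc(O[Si](C)(C)C(C)(C)C)c([Mg]Cl)c1O[Mg]Cl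
F3 | step 10 | silyl enol ether as in 17 but as both C2 epimers | CC(C)=CCc1c(O[Si](C)(C)C(C)(C)C)cc(O[Si](C)(C)C(C)(C)C)c2c1OC(c1ccc(O[Si](C(C)C)(C(C)C)C(C)C)c(C[C@H]3OC3(C)C)c1)C=C2O[Si](C)(OCC)OCC
F4 | step 10 | tris-silyl flavanone as both C2 epimers | CC(C)=CCc1c(O[Si](C)(C)C(C)(C)C)cc(O[Si](C)(C)C(C)(C)C)c2c1OC(c1ccc(O[Si](C(C)C)(C(C)C)C(C)C)c(C[C@H]3OC3(C)C)c1)CC2=O
F5 | step 10 | tris-silyl cis-(2R,4R)-flavan-4-ol | CC(C)=CCc1c(O[Si](C)(C)C(C)(C)C)cc(O[Si](C)(C)C(C)(C)C)c2c1O[C@@H](c1ccc(O[Si](C(C)C)(C(C)C)C(C)C)c(C[C@H]3OC3(C)C)c1)C[C@H]2O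
F6 | step 11 | 5,7,4'-triacetate of 19 | CC(C)=CCc1c(OC(C)=O)cc(OC(C)=O)c2c1O[C@H](c1ccc(OC(C)=O)c(C[C@H]3OC3(C)C)c1)CC2=O
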